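The numbers in the tables come from a simulation from invented constants; scatter was added.

Chains fade in both runs.

all flasks: free monomer 1.1 M; initiator 1.8 mM

| flask | protic impurity | remark | time |
|---|---|---|---|
| birch | 0.11 M | run made earlier |  |
| ash | 0.38 M | run made earlier |  |
| zeta | 0.0800 M |  | 3.0 d |
| eta | 0.120 M |  | 3.0 d |
| alpha | 0.150 M |  | 3.0 d |
| theta | 0.250 M |  | 3.0 d |

- birch (time / d: monomer in chains / %, free monomer / %): 0.833: 12.7, 58.5; 1.67: 8.8, 49.5; 2.50: 7.4, 42.6; 3.00: 3.3, 42.0
- ash (time / d: monomer in chains / %, free monomer / %): 0.250: 8.2, 63.0; 0.500: 9.3, 49.7; 1.25: 11.7, 37.1; 3.00: 5.8, 28.0

(scatter of a reading: 1 percentage point)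

1. amount of monomer in chains at the end, in percent of the free monomer charged for zeta, eta, alpha, theta, in this order
2. how that number moves from the first to the last of them (rises, then falls / hardly changes / falls all the way / rises all the way / falls, then rises)

- the earlier runs were read with a standard deviation of 1 percentage point
- "hardly changes" means that all values lie within two and a half points (for a concentration: within two and a half percent of the largest)

Monomer in chains, "chains" below, climbs and then falls in ash and falls from the first reading in birch, and the fall seems to follow the free monomer still present. So we take the natural log of the drop in chains per day, divided by the mean fraction of free monomer over that stretch. From 0.833 d to the end, birch gives 1.24 /d. From 1.25 d to the end, ash gives 1.23 /d. We carry their mean, 1.23 /d, as the chain wear; at fixed free monomer it makes the loss pseudo-first-order.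

Birch ends with more free monomer than ash, 42.0% against 28.0%. Scaled by impurity, that puts theta 8.8 percentage points below zeta. Held over the second half of the time, this gap gives theta, in our reckoning, 1.18 times the chains of zeta. On the mean last reading, 4.55%, that is a rise of 0.81 points, so our estimate is a slight rise that stays within the margin.

The forecast gives 4.3%, 4.6%, 4.8% and 5.3%, so hardly changes, on the ground that “chains therefore reflect only recent monomer flux, which depends weakly on impurity”.

The flasks give 4.56%, 4.71%, 4.82% and 5.21%: hardly changes.

    initiator → 2 initiating radical (k = 0.00220 /min)
    free monomer + initiating radical → growing radical + monomer in chains (k = 5.10 × 10⁵ /M/min)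
    free monomer + growing radical → monomer in chains + growing radical, rate k3*[growing radical]*[free monomer] (k = 16000 /M/min)
    2 growing radical → dead chain (k = 1.00 × 10⁸ /M/s)
    free monomer + monomer in chains → side product (k = 9.20 × 10⁻⁴ /M/min)
    protic impurity + free monomer → quenched substrate (k = 0.00490 /M/min)

In zeta, chains stand at 10.3% after 1.50 d, and the wear over the second half, with free monomer going from 51.4% to 42.6%, leaves 4.33% against the 4.56% found. In theta, free monomer goes from 42.4% to 34.8%, and the same wear leaves 5.02% against 5.21%. Zeta ends with so few chains mainly because growing radicals pair off into dead chain: without that step, chains in zeta end at 99.7% instead of 4.56%.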